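The coupling partner is the charge to settle for the next flask: keep the north recipe, or take the east recipe with twice that amount.

the same everywhere: starting material 0.0010 M; free catalyst 25 µM

|  | coupling partner | protic impurity | remark | time |
|---|---|---|---|---|
| north | 1.5 mM | 0.10 mM | the very flask that is asked about, followed so far |  |
| east | 3 mM | 0.10 mM | run made earlier |  |
| flask | 1.50 mM | 0.100 mM |  | 5.0 min |

north run (percent of the starting material charged)

| time / min | open intermediate / % | product / % | starting material / % |
|---|---|---|---|
| 0.167 | 29.9 | 5.2 | 66.0 |
| 0.250 | 36.8 | 8.8 | 54.1 |
| 0.667 | 43.9 | 33.7 | 21.2 |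
| 1.33 | 30.7 | 65.3 | 4.7 |
| 2.50 | 11.3 | 87.2 | 0.4 |

east run (percent of the starting material charged)

| time / s | open intermediate / % | product / % | starting material / % |
|---|---|---|---|
| 10.0 | 28.1 | 5.5 | 65.2 |
| 15.0 | 34.6 | 12.8 | 53.0 |
| 30.0 | 38.8 | 32.2 | 28.5 |
| 60.0 | 24.9 | 66.2 | 8.8 |
| 120 | 5.8 | 94.5 | 0.6 |

(each reading ± 0.5 percentage points)

- when, up to 5.0 min, the flask holds most open intermediate
- the amount of open intermediate, in percent of the starting material charged, at that time
- the first time at which open intermediate reaches 13%, in the same percent, in min

The highest readings favour less partner, because open intermediate reads higher in north, 43.9% at 0.667 min, than in east, 38.8% at 30.0 s. But the lower charge must still carry the flask through to product, so the balance of partner is written down, counting one partner for each starting material turned to product and, as a caution, one for each protic impurity. In this flask 1.50 mM less 0.0010 M less 0.100 mM leaves 0.400 mM of spare partner S, the partner still unused once both demands are met, and that is 26.7% of its charge. S is positive in this flask, so starting material is the limiting reagent there, and the north charge stays as it is. The flask is the north run itself, so its readings already bracket the peak: 36.8% at 0.250 min, 43.9% at 0.667 min and 30.7% at 1.33 min. The level of 13% is passed before the first reading, which already stands at 29.9% at 0.167 min.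

The forecast gives a peak of 45% at 0.55 min and the level at 0.062 min, holding that “Starting-material loss is nearly first order”.

    starting material + free catalyst → free catalyst + open intermediate (k = 1800 M⁻¹ s⁻¹)
    free catalyst + open intermediate ⇌ catalyst intermediate (K = 940 M⁻¹, k = 2400 M⁻¹ s⁻¹)
    coupling partner + catalyst intermediate → free catalyst + product (k = 1900 M⁻¹ s⁻¹)
    coupling partner + protic impurity → quenched reagent (k = 67.0 M⁻¹ s⁻¹)

The flask peaks at 44.9% at 0.554 min and reaches the level at 0.0563 min. At 0.285 min its protic impurity has a half-life of 0.13 min in the quench, shorter than the 1.6 min of coupling partner in the coupling step. By 2.50 min the protic impurity in the flask stands at 0.0160% of its charge. The flask holds 28% of its partner charge at 5.00 min and 26.7% at 50.0 min, against the reckoned 26.7%. In the neighbouring flask with 0.0060 M of partner, S is 4.90 mM, or 81.7% of its charge, and 82% is left there at 5.00 min.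

Readings and results were computed for substances that don't exist; scatter was added.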